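**Strategy**

The pyranone ring of the flavanone is disconnected at O1–C2 and C3–C4. The feature used is that C2, the carbon between O1 and C3, bears a B ring with a free hydroxyl at C2'. The B-ring fragment is therefore a 2-vinylphenol, a dienophile that a chiral phosphoric acid can bind by hydrogen bonding. In one operation an A-ring salicylaldehyde, trimethyl orthoformate and the 6-vinylchromen-7-ol form both bonds, the pyran ring and the C2 stereocentre as a 2,4-cis 4-methoxyflavan. C4 is oxidised to the ketone afterwards. The aldehyde precursor carries the finished hydroxyalkyl chain, two MOM ethers and one free phenol next to the chain, which becomes O1.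

Key step: step 8

**Remarks**

- Flavonoid numbering is used for 16–20 (O1, C2–C4, A ring C5–C8, B ring C1'–C6'). MOM = methoxymethyl.
- Stereochemical check: the key-step product 16 is (2S,4S), which is the 2,4-cis isomer, and C2 of the target is (S). The substituent priorities at C2 do not change from 16 to 20.
- Assumption: the sense of induction of the phosphoric acid in step 8 cannot be predicted with certainty. The route is written for the antipode that delivers (2S,4S), taken here as (R)-TRIP; the other antipode is used if the opposite sense is found.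
- Design change: the 2'-OH stays free in step 8, where it is needed, and is capped directly afterwards (step 9). A 2'-OH next to an ionisable C4 ether on a 5,7-dioxygenated A ring would otherwise form a 4,2'-ether bridge.

**Route**

Step 1
Reactants: 1 2,4,6-trihydroxybenzaldehyde; 2 prenyl bromide (0.9 equiv)
Product: 3 2,4,6-trihydroxy-3-(3-methylbut-2-en-1-yl)benzaldehyde
Conditions: 10% aq. KOH, 0 °C → rt
Reagents that add atoms: none
Why: Phenoxide C-alkylation (C-prenylation of a phloroglucinol): in water the phenoxide oxygens are hydrogen-bond solvated, so the allylic bromide is taken up by a ring carbon, and since the two free ring positions of 1 are equivalent only one mono-C-prenyl isomer can form, over-alkylation being limited by using the bromide in deficit.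

Step 2
Reactants: 3 2,4,6-trihydroxy-3-(3-methylbut-2-en-1-yl)benzaldehyde
Product: 4 2-hydroxy-4,6-bis(methoxymethoxy)-3-(3-methylbut-2-en-1-yl)benzaldehyde
Conditions: MOMCl (2.1 equiv), i-Pr2NEt, CH2Cl2, 0 °C
Reagents that add atoms: chloromethyl methyl ether, COCCl
Why: Base-mediated O-alkylation (MOM ether formation) under kinetic control: the 4-OH (para to the formyl group, not hydrogen-bonded) and the unhindered 6-OH should react first, while the 2-OH, squeezed between the prenyl and formyl groups and chelated to the carbonyl, is expected to remain free.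

Step 3
Reactants: 4 2-hydroxy-4,6-bis(methoxymethoxy)-3-(3-methylbut-2-en-1-yl)benzaldehyde
Product: 5 2-hydroxy-3-(3-hydroxy-3-methylbutyl)-4,6-bis(methoxymethoxy)benzaldehyde
Conditions: Co(acac)2 (20 mol%), PhSiH3, O2 (1 atm), THF, rt
Reagents that add atoms: dioxygen, O=O
Why: Mukaiyama hydration (cobalt hydride hydrogen-atom transfer, then O2 trapping and reduction): Markovnikov H-atom delivery to the trisubstituted alkene gives the tertiary radical and hence only the tertiary alcohol, under neutral conditions that should leave the MOM ethers, the chelated phenol and the electron-rich aldehyde untouched; no stereocentre is formed.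

Step 4
Reactants: 6 resorcinol; 7 3-methylbut-2-enoic acid
Product: 8 7-hydroxy-2,2-dimethylchroman-4-one
Conditions: Eaton's reagent (P2O5/MeSO3H), 70 °C
Reagents that add atoms: none
Why: Friedel–Crafts acylation para to one hydroxyl of resorcinol followed in the same pot by intramolecular oxa-Michael addition of the ortho hydroxyl to the enone (chromanone annulation), the 7-hydroxy isomer being favoured because acylation between the two hydroxyls is hindered.

Step 5
Reactants: 8 7-hydroxy-2,2-dimethylchroman-4-one
Product: 10 2,2-dimethyl-2H-chromen-7-ol, via 2,2-dimethylchromane-4,7-diol 9 (not isolated)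
Conditions: NaBH4, MeOH, 0 °C → rt; then p-TsOH (cat.), THF, 50 °C
Reagents that add atoms: none
Why: Borohydride reduction of the aryl ketone followed by acid-catalysed E1 dehydration of the benzylic alcohol, which is especially easy because the para hydroxyl stabilises the benzylic cation; the stereocentre of racemic 9 disappears with the alkene.

Step 6
Reactants: 10 2,2-dimethyl-2H-chromen-7-ol
Product: 11 7-hydroxy-2,2-dimethyl-2H-chromene-6-carbaldehyde
Conditions: MgCl2, Et3N, (CH2O)n, MeCN, reflux; aq. HCl work-up
Reagents that add atoms: paraformaldehyde (as formaldehyde), C=O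
Why: Magnesium phenoxide-directed ortho-formylation (Casnati–Skattebøl type): formaldehyde is delivered within the magnesium chelate only ortho to the hydroxyl, at the open C6 and not at C8 between two oxygens, and a second formaldehyde oxidises the benzylic alkoxide to the aldehyde; the basic medium spares the acid-sensitive chromene.

Step 7
Reactants: 11 7-hydroxy-2,2-dimethyl-2H-chromene-6-carbaldehyde
Product: 12 2,2-dimethyl-6-vinyl-2H-chromen-7-ol
Conditions: Ph3PCH3Br (2.5 equiv), KOt-Bu (2.5 equiv), THF, 0 °C → rt; stored cold and used promptly
Reagents that add atoms: methyltriphenylphosphonium bromide, C[P+](c1ccccc1)(c1ccccc1)c1ccccc1.[Br-]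
Why: Wittig methylenation with excess unstabilised ylide (one equivalent is consumed by the phenol) turns the formyl group into the vinyl group and does not touch the chromene alkene.

Step 8
Reactants: 5 2-hydroxy-3-(3-hydroxy-3-methylbutyl)-4,6-bis(methoxymethoxy)benzaldehyde; 12 2,2-dimethyl-6-vinyl-2H-chromen-7-ol (1.3 equiv); 13 trimethyl orthoformate (2 equiv)
Product: 16 6-[(2S,4S)-8-(3-hydroxy-3-methylbutyl)-4-methoxy-5,7-bis(methoxymethoxy)chroman-2-yl]-2,2-dimethyl-2H-chromen-7-ol (the 2,4-cis 4-methoxyflavan), via dimethyl acetal 14 (not isolated), via methoxy o-quinone methide 15 (not isolated)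
Conditions: 5, 13, (R)-TRIP (10 mol%), 5 Å MS, CH2Cl2, 0 °C; then 12 added slowly, −40 °C; Et3N quench; Et3N-deactivated silica
Reagents that add atoms: none
Why: Proposed new method: the acid and the orthoformate convert 5 into acetal 14, which expels methanol to give the methoxy-substituted o-quinone methide 15 (an aryl-stabilised oxocarbenium paired with the chiral phosphate); the phosphate also hydrogen-bonds the 2'-OH of 12, whose vinyl CH2 terminus attacks the electrophilic carbon (C3–C4), and the A-ring phenol oxygen then closes onto the B-ring benzylic carbon (O1–C2). The closest known reaction types are chiral phosphoric acid catalysed [4+2] cycloadditions of o-quinone methides with 2-vinylphenols and the achiral acid-mediated assembly of 2,4-cis-4-alkoxyflavans from salicylaldehydes, orthoformates and styrenes; their combination is the untested part. The pyran ring is closed in an asynchronous inverse-electron-demand oxa-[4+2] mode, C–C bond first and then a 6-exo-trig capture of the B-ring quinone-methide-like cation by oxygen. C4 is set by the face of 15 left open in the phosphate pocket, and C2 follows from the endo-type arrangement that puts aryl and methoxy cis, so a single (2S,4S) enantiomer is expected from the matching catalyst antipode. Regiochemistry needs no help beyond polarity (nucleophilic CH2 to the acetal carbon) and the fact that the only free A-ring phenol lies next to the side chain, so the chain ends at C8; chemoselectivity for the vinyl group over the hindered chromene alkene and over aromatic C-alkylation rests on hydrogen-bond delivery. Low temperature and an amine quench are required because the C4 ether of 16 can re-ionise and be captured by the free 2'-OH.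

Step 9
Reactants: 16 the (2S,4S)-4-methoxyflavan with free 2'-OH
Product: 17 4-[(2S,4S)-4-methoxy-5,7-bis(methoxymethoxy)-2-[7-(methoxymethoxy)-2,2-dimethyl-2H-chromen-6-yl]chroman-8-yl]-2-methylbutan-2-ol
Conditions: MOMCl (1.3 equiv), i-Pr2NEt, CH2Cl2, 0 °C → rt
Reagents that add atoms: chloromethyl methyl ether, COCCl
Why: Phenol O-alkylation (MOM ether formation) in a basic medium in which the labile C4 ether cannot ionise; the cap removes the internal nucleophile that could bridge O2' to C4 and shields the electron-rich phenol from the later oxidant, and the tertiary alcohol is much slower to react.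

Step 10
Reactants: 17 the (2S,4S)-4-methoxyflavan tris-MOM ether
Product: 18 (2S,4RS)-8-(3-hydroxy-3-methylbutyl)-5,7-bis(methoxymethoxy)-2-[7-(methoxymethoxy)-2,2-dimethyl-2H-chromen-6-yl]chroman-4-ol (both C4 epimers)
Conditions: PPTS (0.2 equiv), THF/H2O (3:1), rt → 40 °C
Reagents that add atoms: water, O
Why: Acid-catalysed SN1 ether-to-alcohol exchange (solvolysis): the C4 ether ionises under very weak acid because the cation is stabilised by O1, O5 and O7 in ortho/para positions, water in large excess captures it, the aryl MOM acetals need much stronger acid, and the configuration at C4 is irrelevant while C2 is not involved.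

Step 11
Reactants: 18 the flavan-4-ol tris-MOM ether
Product: 19 (2S)-8-(3-hydroxy-3-methylbutyl)-5,7-bis(methoxymethoxy)-2-[7-(methoxymethoxy)-2,2-dimethyl-2H-chromen-6-yl]chroman-4-one
Conditions: Dess–Martin periodinane (1.3 equiv), pyridine, CH2Cl2, 0 °C → rt
Reagents that add atoms: none
Why: Dess–Martin oxidation of the secondary benzylic alcohol (both C4 epimers converge) to the aryl ketone under buffered, non-basic conditions, so the tertiary alcohol and the chromene are untouched and base-induced retro-oxa-Michael opening at C2 cannot occur.

Step 12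
Reactants: 19 the (2S)-flavanone tris-MOM ether
Product: 20 (2S)-5,7-dihydroxy-2-(7-hydroxy-2,2-dimethyl-2H-chromen-6-yl)-8-(3-hydroxy-3-methylbutyl)chroman-4-one (CNP0423488.1)
Conditions: 3 M aq. HCl/THF (1:4), 40 °C, stopped at full conversion
Reagents that add atoms: none
Why: Acid-catalysed hydrolysis of the three aryl methoxymethyl acetals; dilute aqueous acid at mild temperature, with no base at any point, is chosen so that the C2 centre is not opened via a phenoxide, and with water as the only nucleophile the tertiary alcohol and the chromene should survive.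

**Compound list**

1 | 2,4,6-trihydroxybenzaldehyde | O=Cc1c(O)cc(O)cc1O | starting material
2 | prenyl bromide (1-bromo-3-methylbut-2-ene) | CC(C)=CCBr | starting material
3 | 2,4,6-trihydroxy-3-(3-methylbut-2-en-1-yl)benzaldehyde | CC(C)=CCc1c(O)cc(O)c(C=O)c1O | intermediate
4 | 2-hydroxy-4,6-bis(methoxymethoxy)-3-(3-methylbut-2-en-1-yl)benzaldehyde | CC(C)=CCc1c(O)c(C=O)c(OCOC)cc1OCOC | intermediate
5 | 2-hydroxy-3-(3-hydroxy-3-methylbutyl)-4,6-bis(methoxymethoxy)benzaldehyde | CC(C)(O)CCc1c(O)c(C=O)c(OCOC)cc1OCOC | intermediate
6 | resorcinol | Oc1cccc(O)c1 | starting material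
7 | 3-methylbut-2-enoic acid | CC(C)=CC(O)=O | starting material
8 | 7-hydroxy-2,2-dimethylchroman-4-one | CC1(C)CC(=O)c2ccc(O)cc2O1 | intermediate
9 | 2,2-dimethylchromane-4,7-diol (racemic, not isolated) | CC1(C)CC(O)c2ccc(O)cc2O1 | intermediate
10 | 2,2-dimethyl-2H-chromen-7-ol | CC1(C)C=Cc2ccc(O)cc2O1 | intermediate
11 | 7-hydroxy-2,2-dimethyl-2H-chromene-6-carbaldehyde | CC1(C)C=Cc2cc(C=O)c(O)cc2O1 | intermediate
12 | 2,2-dimethyl-6-vinyl-2H-chromen-7-ol | C=Cc1cc2c(cc1O)OC(C)(C)C=C2 | intermediate
13 | trimethyl orthoformate | COC(OC)OC | starting material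
14 | 2-(dimethoxymethyl)-6-(3-hydroxy-3-methylbutyl)-3,5-bis(methoxymethoxy)phenol (dimethyl acetal of 5, not isolated) | COC(OC)c1c(O)c(CCC(C)(C)O)c(OCOC)cc1OCOC | intermediate
15 | 2-(3-hydroxy-3-methylbutyl)-6-(methoxymethylidene)-3,5-bis(methoxymethoxy)cyclohexa-2,4-dien-1-one (methoxy o-quinone methide, alkene geometry not assigned, not isolated) | COC=C1C(=O)C(CCC(C)(C)O)=C(OCOC)C=C1OCOC | intermediate
16 | 6-[(2S,4S)-8-(3-hydroxy-3-methylbutyl)-4-methoxy-5,7-bis(methoxymethoxy)chroman-2-yl]-2,2-dimethyl-2H-chromen-7-ol | CC(C)(O)CCc1c(OCOC)cc(OCOC)c2c1O[C@H](c1cc3c(cc1O)OC(C)(C)C=C3)C[C@@H]2OC | intermediate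
17 | 4-[(2S,4S)-4-methoxy-5,7-bis(methoxymethoxy)-2-[7-(methoxymethoxy)-2,2-dimethyl-2H-chromen-6-yl]chroman-8-yl]-2-methylbutan-2-ol | CC(C)(O)CCc1c(OCOC)cc(OCOC)c2c1O[C@H](c1cc3c(cc1OCOC)OC(C)(C)C=C3)C[C@@H]2OC | intermediate
18 | (2S,4RS)-8-(3-hydroxy-3-methylbutyl)-5,7-bis(methoxymethoxy)-2-[7-(methoxymethoxy)-2,2-dimethyl-2H-chromen-6-yl]chroman-4-ol | CC(C)(O)CCc1c(OCOC)cc(OCOC)c2c1O[C@H](c1cc3c(cc1OCOC)OC(C)(C)C=C3)CC2O | intermediate
19 | (2S)-8-(3-hydroxy-3-methylbutyl)-5,7-bis(methoxymethoxy)-2-[7-(methoxymethoxy)-2,2-dimethyl-2H-chromen-6-yl]chroman-4-one | CC(C)(O)CCc1c(OCOC)cc(OCOC)c2c1O[C@H](c1cc3c(cc1OCOC)OC(C)(C)C=C3)CC2=O | intermediate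
20 | (2S)-5,7-dihydroxy-2-(7-hydroxy-2,2-dimethyl-2H-chromen-6-yl)-8-(3-hydroxy-3-methylbutyl)chroman-4-one | CC(C)(O)CCc1c(O)cc(O)c2c1O[C@H](c1cc3c(cc1O)OC(C)(C)C=C3)CC2=O | target

**Count**

Total steps: 12 (aldehyde arm 3, styrene arm 4, key step 1, end game 4).
Longest linear sequence: 9 steps (steps 4, 5, 6, 7, 8, 9, 10, 11, 12, from resorcinol).

**Steps most likely to fail**

Step 8 (proposed new method). Three processes may defeat it:
- poor facial control by the phosphate, or poor cis transmission to C2;
- re-ionisation of the C4 ether in the product and capture by the free 2'-OH, giving a 4,2'-bridged ether;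
- acid-induced oligomerisation of the electron-rich vinylphenol before it is intercepted.

The fallback uses only known chemistry and sets out from 12 (with 5 and 13 unchanged). Compound 12 is O-alkylated (MOMCl, i-Pr2NEt, CH2Cl2) to 7-(methoxymethoxy)-2,2-dimethyl-6-vinyl-2H-chromene F1, an ordinary electron-rich styrene with no internal nucleophile. F1, 5 and 13 are then combined under the established achiral acid-mediated three-component protocol (catalytic Sc(OTf)3, CH2Cl2, 0 °C). This should give the racemic 2,4-cis 4-methoxyflavan tris-MOM ether F2. Preparative HPLC on a chiral stationary phase separates the enantiomers. The (2S,4S) enantiomer is 17, where the route is rejoined at step 10; step 9 is no longer needed. The absolute configuration would be assigned at the flavanone stage by ECD.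

Step 10. The C4 cation may lose H3 to give the flav-3-ene instead of taking up water; a 2-aryl-2H-chromene can ionise at C2 and erode the configuration. Alternatively, acid strong enough to ionise C4 may start to strip the MOM acetals. The fallback sets out from 17 and returns at 19, bypassing 18. It is a direct hydride-abstraction oxidation of the benzylic methyl ether with DDQ in CH2Cl2/pH 7 buffer at 0 °C. The resulting methoxy-oxocarbenium adds water and the hemiketal collapses to the ketone and methanol. Loss of H3 from this ion leads only to an enol ether that hydrolyses to the same ketone. This fallback makes no new compound (F0).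

Step 12. Protic acid may open the pyranone ring reversibly (a chalcone-type pathway helped by the electron-rich B ring), with loss of configuration at C2. It may also add across the electron-rich chromene double bond, or cyclise the tertiary alcohol onto the freed 7-OH. The fallback sets out from 19 and returns at 20 by a non-protic silyl-transfer deprotection. TMSOTf/2,2'-bipyridyl in MeCN at 0 °C converts the three aryl MOM ethers into aryl trimethylsilyl ethers and silylates the tertiary alcohol, giving the tetrakis(trimethylsilyl) ether F3. The Si–O bonds are then cleaved with KHF2 in MeOH at rt, a nearly neutral medium, to give 20.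

**Further compounds**

F1 | step 8 | 7-(methoxymethoxy)-2,2-dimethyl-6-vinyl-2H-chromene | C=Cc1cc2c(cc1OCOC)OC(C)(C)C=C2
F2 | step 8 | racemic 2,4-cis 4-methoxyflavan tris-MOM ether (1:1 mixture of 17 and its enantiomer) | CC(C)(O)CCc1c(OCOC)cc(OCOC)c2c1O[C@H](c1cc3c(cc1OCOC)OC(C)(C)C=C3)C[C@@H]2OC.CC(C)(O)CCc1c(OCOC)cc(OCOC)c2c1O[C@@H](c1cc3c(cc1OCOC)OC(C)(C)C=C3)C[C@H]2OC
F0 | step 10 | none | none
F3 | step 12 | (2S)-2-[2,2-dimethyl-7-(trimethylsilyloxy)-2H-chromen-6-yl]-8-[3-methyl-3-(trimethylsilyloxy)butyl]-5,7-bis(trimethylsilyloxy)chroman-4-one | CC(C)(O[Si](C)(C)C)CCc1c(O[Si](C)(C)C)cc(O[Si](C)(C)C)c2c1O[C@H](c1cc3c(cc1O[Si](C)(C)C)OC(C)(C)C=C3)CC2=O
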